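## Retrosynthetic overview
1. Ring C is opened last at C2–O1 (retro-oxa-Michael) to the open-chain 2',4'-dihydroxychalcone. In the forward direction, a chalcone-isomerase-like, catalyst-controlled closure of the unprotected chalcone sets C2 (S) in the final step.
2. The chalcone Cα=Cβ bond comes from a Claisen–Schmidt union of 3-prenylresacetophenone (ring A) with 2,2-dimethyl-8-prenylchroman-6-carbaldehyde (rings B and D).
3. Ring D is opened at O–CMe2 to 4-hydroxy-3,5-diprenylbenzaldehyde. The forward prenylphenol-to-chroman cycloisomerisation is self-limiting, because one OH faces two identical prenyl groups.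
4. All three prenyl groups come from direct phenoxide C-prenylation of 2,4-dihydroxyacetophenone and 4-hydroxybenzaldehyde with prenyl bromide. No protecting groups are used.
5. Ring order: rings A and B are bought, ring D is closed first, and ring C is closed last.

Assumption: the quinidine-derived thiourea is taken to give the (2S) product. The first run is checked by ECD (2S shows a positive band near 330 nm and a negative band near 290 nm). The quinine-derived pseudo-enantiomer replaces it if the sense is opposite.

## Route

Step 1
Reactants: 1 2,4-dihydroxyacetophenone; 2 prenyl bromide (1-bromo-3-methylbut-2-ene)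
Product: 3 1-[2,4-dihydroxy-3-(3-methylbut-2-enyl)phenyl]ethanone
Conditions: KOH (1.1 equiv, 10% aq), 2 (1.0 equiv, dropwise), 0 °C to rt, 16 h; SiO2 (expected about 30%)
Reagents that add atoms: prenyl bromide (2), CC(C)=CCBr
Why: Nuclear prenylation (phenoxide C-alkylation, SN2 on the allylic bromide): in water the phenoxide oxygens are masked by hydrogen bonding, so the most electron-rich ring carbon, C3 between the two oxygens, attacks, and the 5-prenyl and 4-O-prenyl isomers are removed on silica.

Step 2
Reactants: 4 4-hydroxybenzaldehyde; 2 prenyl bromide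
Product: 6 4-hydroxy-3,5-bis(3-methylbut-2-enyl)benzaldehyde, via monoprenyl aldehyde 5 (not isolated)
Conditions: KOH (2.4 equiv, 10% aq), 2 (2.3 equiv, slow addition), rt, 36 h; SiO2 (expected 20–25%)
Reagents that add atoms: prenyl bromide (2), CC(C)=CCBr
Why: Twofold nuclear prenylation in water: the para position is blocked by CHO and the two ortho positions are equivalent, so C-alkylation can only give 5 and then 6, while the neutral O-prenyl ethers are easily separated.

Step 3
Reactants: 6 4-hydroxy-3,5-bis(3-methylbut-2-enyl)benzaldehyde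
Product: 7 2,2-dimethyl-8-(3-methylbut-2-enyl)-3,4-dihydro-2H-chromene-6-carbaldehyde
Conditions: p-toluenesulfonic acid monohydrate (10 mol %), toluene (0.05 M), 60 °C, 2–4 h, quench with Et3N as soon as 6 is gone (expected about 80%)
Reagents that add atoms: none
Why: Brønsted-acid-catalysed intramolecular Markovnikov hydroalkoxylation (6-endo-trig cycloisomerisation of an ortho-prenylphenol): either prenyl gives the same chroman, and the reaction stops after one ring because no OH is left for the second alkene, which stays as the thermodynamically preferred trisubstituted olefin; no stereocentre is formed.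

Step 4
Reactants: 3 1-[2,4-dihydroxy-3-(3-methylbut-2-enyl)phenyl]ethanone; 7 2,2-dimethyl-8-(3-methylbut-2-enyl)-3,4-dihydro-2H-chromene-6-carbaldehyde
Product: 9 (E)-1-[2,4-dihydroxy-3-(3-methylbut-2-enyl)phenyl]-3-[2,2-dimethyl-8-(3-methylbut-2-enyl)-3,4-dihydro-2H-chromen-6-yl]prop-2-en-1-one, via aldol adduct 8 (not isolated)
Conditions: KOH (50% aq, 12 equiv), EtOH, N2, rt, 48–72 h; pour into ice-cold 1 M HCl (pH 5); SiO2 to remove any racemic flavanone (expected about 55%)
Reagents that add atoms: none
Why: Claisen–Schmidt condensation (crossed aldol, then E1cB dehydration): 7 cannot enolise and carries no deactivating phenoxide because its phenol is tied up in ring D, the methyl ketone of 3 is the only enolisable partner, and the conjugated (E)-enone is the thermodynamic product and stays ring-open at high pH as its phenoxide.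

Step 5
Reactants: 9 the (E)-chalcone
Product: 10 (2S)-7-hydroxy-8-(3-methylbut-2-enyl)-2-[2,2-dimethyl-8-(3-methylbut-2-enyl)-3,4-dihydro-2H-chromen-6-yl]-2,3-dihydro-4H-chromen-4-one
Conditions: N-[3,5-bis(trifluoromethyl)phenyl]-N'-[(9R)-6'-methoxycinchonan-9-yl]thiourea (quinidine-derived, 20 mol %), toluene (0.05 M), 4 Å molecular sieves, 25 °C, 72–96 h, stop at 50–60% conversion; load directly on SiO2 (recover and recycle 9); recrystallise to raise ee
Reagents that add atoms: none
Why: Proposed new method: an enantioselective 6-endo-trig intramolecular oxa-Michael addition on the unactivated, fully unprotected chalcone, in which the thiourea N–H pair binds the enone carbonyl in place of the internal 2'-OH···O=C hydrogen bond while the quinuclidine nitrogen takes the 2'-OH proton (the same acid/base division of labour as in chalcone isomerase), so that the phenolic oxygen is delivered to the Si face of Cβ inside the chiral pocket and proton return from the quinuclidinium gives the (2S) centre under kinetic control; the closest known reaction type is the cinchona-thiourea-catalysed cyclisation of 2'-hydroxychalcones and of their α-alkoxycarbonyl-activated analogues to flavanones, and the extension lies in the free 4'-OH, the electron-rich ring B and the demand for high ee without an activating group.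

## Compound list
1 | 2,4-dihydroxyacetophenone | CC(=O)c1ccc(O)cc1O | starting material
2 | prenyl bromide (1-bromo-3-methylbut-2-ene) | CC(C)=CCBr | starting material
3 | 1-[2,4-dihydroxy-3-(3-methylbut-2-enyl)phenyl]ethanone | CC(=O)c1ccc(O)c(CC=C(C)C)c1O | intermediate
4 | 4-hydroxybenzaldehyde | O=Cc1ccc(O)cc1 | starting material
5 | 4-hydroxy-3-(3-methylbut-2-enyl)benzaldehyde (formed in the flask, not isolated) | O=Cc1ccc(O)c(CC=C(C)C)c1 | intermediate
6 | 4-hydroxy-3,5-bis(3-methylbut-2-enyl)benzaldehyde | O=Cc1cc(CC=C(C)C)c(O)c(CC=C(C)C)c1 | intermediate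
7 | 2,2-dimethyl-8-(3-methylbut-2-enyl)-3,4-dihydro-2H-chromene-6-carbaldehyde | O=Cc1cc(CC=C(C)C)c2OC(C)(C)CCc2c1 | intermediate
8 | racemic β-hydroxyketone aldol adduct of 3 and 7 (formed in the flask, not isolated) | CC(C)=CCc1c(O)ccc(C(=O)CC(O)c2cc(CC=C(C)C)c3OC(C)(C)CCc3c2)c1O | intermediate
9 | (E)-2',4'-dihydroxy-3'-prenylchalcone whose ring B is the 2,2-dimethyl-8-prenylchroman-6-yl unit | CC(C)=CCc1c(O)ccc(C(=O)/C=C/c2cc(CC=C(C)C)c3OC(C)(C)CCc3c2)c1O | intermediate
10 | (2S)-7-hydroxy-8-prenyl-2-(2,2-dimethyl-8-prenylchroman-6-yl)chroman-4-one, CNP0272905.1 | CC(C)=CCc1cc([C@@H]2CC(=O)c3ccc(O)c(CC=C(C)C)c3O2)cc2c1OC(C)(C)CC2 | target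

## Step count and risks
Total step count: 5.
Longest linear sequence: 4 steps (4 → 6 → 7 → 9 → 10).

**Step 5 (highest risk).**
- The acidic 4'-OH can occupy the quinuclidine unproductively.
- The alkoxy-substituted ring B lowers the electrophilicity of Cβ.
- The chalcone/flavanone equilibrium limits conversion and erodes ee if the reaction is left too long.

The fallback sets out from 9 and comes back at 10. The chalcone is cyclised without stereocontrol (NaOAc, EtOH, reflux) to the racemic flavanone F1. This is separated by preparative chiral SFC (amylose tris(3,5-dimethylphenylcarbamate) phase, CO2/MeOH) into 10 and the (2R)-flavanone F2. The unwanted antipode is reopened with KOH/EtOH followed by cold HCl to give 9 again, so the material is recycled rather than lost.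

**Step 2.** The formyl group makes the phenoxide a poor carbon nucleophile. O-alkylation and incomplete second prenylation therefore keep the yield low.

The fallback sets out from 4 and comes back at 6.
- Bromination with Br2 (2.1 equiv) in AcOH at rt passes through 3-bromo-4-hydroxybenzaldehyde F3 and gives 3,5-dibromo-4-hydroxybenzaldehyde F4.
- A twofold Stille coupling follows, using tributyl(3-methylbut-2-enyl)stannane (2.5 equiv) and Pd(PPh3)4 (5 mol %) in DMF at 90 °C.
- It passes through 3-bromo-4-hydroxy-5-(3-methylbut-2-enyl)benzaldehyde F5 and delivers 6 with linear prenyl groups at positions fixed by the halogens.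

**Step 4.** The doubly deprotonated ketone 3 enolises reluctantly, so the condensation may be slow and compete with Cannizzaro loss of 7.

The fallback sets out from 3 and comes back at 9.
- The non-chelated 4-OH is masked selectively (MOMCl, K2CO3, acetone, rt) to give 1-[2-hydroxy-4-(methoxymethoxy)-3-(3-methylbut-2-enyl)phenyl]ethanone F6.
- This is condensed with 7 (KOH, EtOH, rt) through the racemic MOM-protected aldol adduct F7 to the 4'-O-MOM chalcone F8.
- Brief treatment with 3 M HCl in MeOH at 50 °C removes the acetal to give 9.

## Further compounds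
F1 | step 5 | racemic 7-hydroxy-8-prenyl-2-(2,2-dimethyl-8-prenylchroman-6-yl)chroman-4-one | CC(C)=CCc1cc(C2CC(=O)c3ccc(O)c(CC=C(C)C)c3O2)cc2c1OC(C)(C)CC2
F2 | step 5 | (2R)-7-hydroxy-8-prenyl-2-(2,2-dimethyl-8-prenylchroman-6-yl)chroman-4-one | CC(C)=CCc1cc([C@H]2CC(=O)c3ccc(O)c(CC=C(C)C)c3O2)cc2c1OC(C)(C)CC2
F3 | step 2 | 3-bromo-4-hydroxybenzaldehyde | O=Cc1ccc(O)c(Br)c1
F4 | step 2 | 3,5-dibromo-4-hydroxybenzaldehyde | O=Cc1cc(Br)c(O)c(Br)c1
F5 | step 2 | 3-bromo-4-hydroxy-5-(3-methylbut-2-enyl)benzaldehyde | O=Cc1cc(Br)c(O)c(CC=C(C)C)c1
F6 | step 4 | 1-[2-hydroxy-4-(methoxymethoxy)-3-(3-methylbut-2-enyl)phenyl]ethanone | CC(=O)c1ccc(OCOC)c(CC=C(C)C)c1O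
F7 | step 4 | racemic MOM-protected aldol adduct of F6 and 7 | CC(C)=CCc1c(OCOC)ccc(C(=O)CC(O)c2cc(CC=C(C)C)c3OC(C)(C)CCc3c2)c1O
F8 | step 4 | (E)-4'-O-MOM chalcone | CC(C)=CCc1c(OCOC)ccc(C(=O)/C=C/c2cc(CC=C(C)C)c3OC(C)(C)CCc3c2)c1O
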